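# Proposed total synthesis of (2R,3S)-3-aryl flavanone–flavone dimer 23 (CNP0324936.1)

## Analysis of the target

Compound 23 is a biflavonoid: a flavanone (rings A, C and B, the naringenin skeleton) is joined through C3 of ring C to a flavone (the apigenin skeleton). The 4-hydroxyphenyl ring of the flavone is called ring D here; C3 is bonded to the ring D carbon ortho to the ring D hydroxyl, and the chromone sits para to that hydroxyl.

Ring C (O1, C2, C3, C4, C4a, C8a) holds the only two stereocentres, C2 (R, bearing ring B) and C3 (S, bearing ring D). Reading the SMILES places ring B and ring D on opposite faces, so 23 is the 2,3-trans isomer with both aryl groups pseudo-equatorial.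

The two centres differ in lability. C3–H is α to the C4 ketone and benzylic and epimerises easily, so trans is simply the thermodynamic arrangement. C2 can be lost only by β-elimination of the ring A phenoxide (retro-oxa-Michael opening to a chalcone), which base can trigger. The absolute configuration of the molecule therefore rests on C2.

The sensitive groups are six phenols (oxidation-prone, to be unmasked without base), the reducible chromone enone, and the β-aryloxy ketone of ring C.

The difficulty is congestion at C3, a tertiary carbon flanked by the C2 aryl group, the C4 carbonyl and an ortho-substituted aryl ring, combined with the need for a single enantiomer.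

The strategy rests on one feature: C3 is the only atom between C2 and C4. Deleting it and bonding C2 to C4 leaves the flat, achiral 2-aryl-3-silyloxybenzofuran 5. Both bonds to C3 can then come from one carbon donor that already carries ring D.

## Retrosynthetic reasoning

**Protecting groups (23 ⇐ 22 ⇐ 21).** The phenols are unmasked last. Five are benzyl ethers, removed from 22 by hydrogenolysis; the ring D phenol is a triisopropylsilyl ether, removed from 21 by fluoride. The ring D oxygen is silylated and not benzylated because it sits ortho to the future carbene carbon: a benzyl ether there would offer a benzylic C–H bond in a 1,5-relationship for intramolecular insertion, and the silyl ether does not. No skeletal bond is cut, and both deprotections avoid base.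

**C3 configuration (21 ⇐ 20).** The trans compound 21 is traced back to its C3 epimer, the 2,3-cis flavanone 20. Because trans is the more stable isomer, enolisation toward C3 converts 20 into 21. The forward synthesis therefore only has to deliver C2 in the correct absolute sense; C3 is needed beforehand only as the element that controls C2.

**Key disconnection (20 ⇐ 5 + 17).** The bonds C2–C3 and C3–C4 are cut, and C2 is rejoined to C4. C3, with its hydrogen and ring D, becomes the carbene carbon of aryldiazomethane 17; the rest becomes the benzofuran enol silane 5.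
- The cut is made here because C3 is the most congested carbon and the only one whose removal makes the remainder achiral. Cutting O1–C2 or C4–C4a instead would leave open-chain precursors with stereocentres still to be controlled.
- It gains two skeletal bonds and ring C in one operation, with C4 already a ketone.
- The regiochemistry is fixed by construction: the new carbon can only lie between C2 and C4. A Lewis-acid diazo homologation of ketone 4 could instead insert it between C4 and C4a by aryl migration.
- The forward reaction has to cyclopropanate the C2=C4 bond of 5 enantioselectively (18), release cyclopropanol 19, and break the C2–C4 bond homolytically with hydrogen transfer to C2.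

**Carbene precursor (17 ⇐ 16 ⇐ 15 ⇐ 14).** The non-stabilised diazo compound 17 is not isolated. It is released in the flask from the sodium salt 16 of tosylhydrazone 15, which comes from aldehyde 14 by condensation.

**Formyl group and silyl ether (14 ⇐ 13 ⇐ 12).** The C–C bond between ring D and the formyl carbon is cut back to aryl bromide 13 (palladium-catalysed formylation). The bromine is carried from the start because it marks the ring D carbon that will bond to C3. Silyl ether 13 comes from phenol 12.

**Chromone ring (12 ⇐ 11 ⇐ 10 ⇐ 7 + 9; 7 ⇐ 6, 9 ⇐ 8).** The chromone O1–C2 bond and the C2=C3 unsaturation are traced back to 2'-hydroxychalcone 10 by oxidative cyclisation through 11. The enone C=C of 10 is cut by an aldol disconnection into ketone 7 and aldehyde 9, which come from 6 and 8 by selective O-alkylation.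

**Enol silane (5 ⇐ 4 ⇐ 2 + 3; 2 ⇐ 1).** Enol silane 5 is the O-silylated enol of ketone 4. The C2–aryl bond of 4 is cut by a ketone α-arylation disconnection into benzofuranone 2 and aryl bromide 3; 2 is the dibenzyl ether of 1. The precursor is reached in three steps and contains no stereocentre.

## Alternatives that were turned down

**Alternative 1: β-lactone as strained acyl donor.**
- Disconnection: C2–C3 together with a temporary bond from the C2 oxygen to C4, held in the cis-3,4-diaryl oxetan-2-one A1.
- Forward key step: catalytic asymmetric [2+2] cycloaddition of the ring D aryl ketene A2 with 4-(benzyloxy)benzaldehyde A3 under a silylated cinchona alkaloid and a lithium Lewis acid. The lactone carbonyl must then acylate ring A at carbon (C4–C4a), and the C2 oxygen must be joined to C8a.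
- For it: the asymmetric ketene–aldehyde cycloaddition is an established reaction class with reliable cis selectivity, the two fragments are simple, and C2 is set directly by the catalyst. On precedent for the enantioselective event it is stronger than the chosen route.
- Against it for this target:
  - A2 is a monosubstituted, ortho-substituted aryl ketene, prone to dimerise.
  - A1 is a 4-aryl β-lactone with an ionisable benzylic C–O bond. It should lose its carboxyl group as a stilbene on warming, and the electron-rich ring A arene is likely to open it at the alkyl–oxygen bond instead of the acyl–oxygen bond.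
  - After the key step, ring C still needs two further bond formations on a hindered, epimerisable intermediate.
- Comparison: the chosen route forms both bonds to C3 with ring A and O1 already in place, so only epimerisation and deprotection follow the key step.

**Alternative 2: carbene-catalysed acyl anion closing ring C onto a quinone methide.**
- Disconnection: C3–C4 only.
- Forward key step: in aldehyde A5, fluoride desilylates ring D and acetate is lost, giving an ortho-quinone methide at C3. A triazolium-derived carbene converts the ring A aldehyde into an acyl anion equivalent that adds intramolecularly to C3, giving A4.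
- For it: acyl-anion additions to fluoride-generated ortho-quinone methides are known, the closure is an intramolecular six-membered one, C4 arrives as the ketone, the basic medium would give the trans isomer directly, and A4 is one deprotection from 23. On closeness to precedent it is stronger than the chosen route.
- Against it for this target:
  - The stereochemical problem is moved into the precursor. A5 needs C2 as a single enantiomer inside a hindered, open-chain aryl benzylic ether with a differentiated oxygen at C3, which costs many steps.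
  - The quinone methide carries a hydrogen on C2 and can tautomerise to a 2-hydroxystilbene enol ether, erasing C2.
  - The ring A aryloxide is a leaving group β to the developing enolate.
- Comparison: the chosen route replaces a long chiral precursor by a flat one made in three steps, and sets the stereochemistry in the bond-forming event itself.

**Alternative 3: ortho-quinone methide oxa-Diels–Alder with a polarised stilbene.**
- Disconnection: O1–C2 and C3–C4.
- Forward key step: a BINOL-derived chiral phosphoric acid and an orthoformate convert salicylaldehyde A8 into its 4-methoxy ortho-quinone methide, which adds across the (E)-stilbene A7 to give the 2,3-trans-4-methoxyflavan A6.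
- For it: two ring bonds and all ring C stereocentres form at once from two fragments, so it is as convergent as the chosen route. The polarity of A7 (the 4-benzyloxyphenyl end stabilises positive charge better) matches the required regiochemistry. The E geometry gives the trans arrangement directly, with no epimerisation step, and on this point it is stronger than the chosen route.
- Against it for this target:
  - C4 arrives as a methyl ether at the alcohol oxidation level. It has to be unmasked and oxidised in the presence of electron-rich rings and the benzylic C2–H.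
  - A 1,2-diaryl alkene carrying an electron-poor ring D is a sluggish partner for the cationic heterodiene, and a stepwise cationic pathway can erode both the trans relationship and the enantioselectivity.
- Comparison: the chosen route delivers C4 as the ketone and needs no redox step after the key step.

Key step: step 11

## Route

Remarks on the chemistry:
- Flavanone numbering (O1, C2, C3, C4, C4a, C8a) is used for the atoms of ring C in all intermediates, including 5, 18 and 19.
- Assumption: Rh2(S-PTAD)4 is taken to deliver the carbene carbon of 18 in the (1R) configuration. The sense of induction on this substrate has to be established, and Rh2(R-PTAD)4 is used instead, with no other change, if it is the reverse.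

Step 1
Reactants: 1 4,6-dihydroxy-1-benzofuran-3(2H)-one
Product: 2 4,6-bis(benzyloxy)-1-benzofuran-3(2H)-one
Conditions: BnBr (2.1 equiv), K2CO3, DMF, rt
Reagents that add atoms: benzyl bromide, BrCc1ccccc1
Why: Williamson etherification of the two phenols, which are far more acidic than the C2 methylene under carbonate conditions; the near-stoichiometric charge of benzyl bromide limits C2-benzylation.

Step 2
Reactants: 2 4,6-bis(benzyloxy)-1-benzofuran-3(2H)-one; 3 1-(benzyloxy)-4-bromobenzene
Product: 4 rac-4,6-bis(benzyloxy)-2-[4-(benzyloxy)phenyl]-1-benzofuran-3(2H)-one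
Conditions: Pd2(dba)3 (2 mol%), tBu3P·HBF4 (8 mol%), NaOtBu (2.2 equiv), toluene, 70 °C, argon; aq. NH4Cl
Reagents that add atoms: none
Why: Palladium-catalysed ketone α-arylation: the C2 methylene lies between the ketone and the ring oxygen and its enolate is an aromatic 3-oxidobenzofuran, so enolisation is complete and self-aldol is suppressed, and the bulky phosphine promotes C–C reductive elimination. The more hindered product enolate resists a second arylation; C2 forms racemic, which is irrelevant because it becomes sp2 in step 3.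

Step 3
Reactants: 4 rac-4,6-bis(benzyloxy)-2-[4-(benzyloxy)phenyl]-1-benzofuran-3(2H)-one
Product: 5 {[4,6-bis(benzyloxy)-2-[4-(benzyloxy)phenyl]-1-benzofuran-3-yl]oxy}(trimethyl)silane
Conditions: Me3SiOTf, Et3N, CH2Cl2, 0 °C; non-aqueous work-up (hexane/toluene, filtration) under argon
Reagents that add atoms: trimethylsilyl trifluoromethanesulfonate, C[Si](C)(C)OS(=O)(=O)C(F)(F)F
Why: O-silylation of an enolisable ketone whose enol is an aromatic benzofuran, so silicon goes to oxygen and the flat, achiral enol silane results. The trimethylsilyl group is chosen because it can later be removed by simple alcoholysis.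

Step 4
Reactants: 6 1-(2,4,6-trihydroxyphenyl)ethan-1-one
Product: 7 1-[2,4-bis(benzyloxy)-6-hydroxyphenyl]ethan-1-one
Conditions: BnBr (2.1 equiv), K2CO3, DMF, rt
Reagents that add atoms: benzyl bromide, BrCc1ccccc1
Why: Williamson etherification; the hydroxyl hydrogen-bonded to the acetyl carbonyl is the least nucleophilic and stays free when two equivalents of the halide are used.

Step 5
Reactants: 8 3-bromo-4-hydroxybenzaldehyde
Product: 9 3-bromo-4-(methoxymethoxy)benzaldehyde
Conditions: MOMCl, iPr2NEt, CH2Cl2, 0 °C to rt
Reagents that add atoms: chloromethyl methyl ether, COCCl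
Why: O-alkylation of the phenol to its methoxymethyl acetal; masking the phenol prevents the phenoxide from deactivating the aldehyde in the aldol step, and the acetal is stable to hydroxide.

Step 6
Reactants: 7 1-[2,4-bis(benzyloxy)-6-hydroxyphenyl]ethan-1-one; 9 3-bromo-4-(methoxymethoxy)benzaldehyde
Product: 10 (E)-1-[2,4-bis(benzyloxy)-6-hydroxyphenyl]-3-[3-bromo-4-(methoxymethoxy)phenyl]prop-2-en-1-one
Conditions: KOH (3 equiv), EtOH/THF, rt; aq. HCl
Reagents that add atoms: none
Why: Claisen–Schmidt condensation (crossed aldol addition and E1cB dehydration) gives the E-chalcone under thermodynamic control; acetal, benzyl ethers and aryl bromide tolerate ethanolic hydroxide.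

Step 7
Reactants: 10 (E)-1-[2,4-bis(benzyloxy)-6-hydroxyphenyl]-3-[3-bromo-4-(methoxymethoxy)phenyl]prop-2-en-1-one
Product: 12 5,7-bis(benzyloxy)-2-(3-bromo-4-hydroxyphenyl)-4H-chromen-4-one, via MOM-protected flavone 11 (not isolated)
Conditions: I2 (10 mol%), DMSO, 120 °C; then conc. HCl (cat.), MeOH/THF, 50 °C
Reagents that add atoms: none
Why: Iodine-catalysed oxidative cyclisation of a 2'-hydroxychalcone (oxa-Michael closure, α-iodination, loss of HI, with the sulfoxide re-oxidising HI to I2) gives the chromone. The acid formed already loosens the acetal and methanolic HCl completes its removal, while the benzyl ethers stay.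

Step 8
Reactants: 12 5,7-bis(benzyloxy)-2-(3-bromo-4-hydroxyphenyl)-4H-chromen-4-one
Product: 13 5,7-bis(benzyloxy)-2-{3-bromo-4-[(triisopropylsilyl)oxy]phenyl}-4H-chromen-4-one
Conditions: iPr3SiOTf, 2,6-lutidine, CH2Cl2, 0 °C to rt
Reagents that add atoms: triisopropylsilyl trifluoromethanesulfonate, CC(C)[Si](OS(=O)(=O)C(F)(F)F)(C(C)C)C(C)C
Why: Silylation of the phenol; the silyl triflate overcomes the hindrance of the ortho bromine. The bulky silyl ether withstands the bases used later and offers the carbene of step 11 no C–H bond in a 1,5-relationship.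

Step 9
Reactants: 13 5,7-bis(benzyloxy)-2-{3-bromo-4-[(triisopropylsilyl)oxy]phenyl}-4H-chromen-4-one
Product: 14 5-[5,7-bis(benzyloxy)-4-oxo-4H-chromen-2-yl]-2-[(triisopropylsilyl)oxy]benzaldehyde
Conditions: Pd(OAc)2 (2 mol%), P(1-Ad)2nBu (6 mol%), TMEDA, CO/H2 (5 bar), toluene, 100 °C
Reagents that add atoms: carbon monoxide, [C-]#[O+]
Why: Palladium-catalysed reductive carbonylation (formylation) of an aryl bromide: oxidative addition, CO insertion and hydrogenolysis of the acyl–palladium bond. The bulky, electron-rich dialkylphosphine handles the ortho-silyloxy bromide, and the non-nucleophilic medium spares silyl ether, benzyl ethers and chromone.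

Step 10
Reactants: 14 5-[5,7-bis(benzyloxy)-4-oxo-4H-chromen-2-yl]-2-[(triisopropylsilyl)oxy]benzaldehyde
Product: 15 N'-[(E)-{5-[5,7-bis(benzyloxy)-4-oxo-4H-chromen-2-yl]-2-[(triisopropylsilyl)oxy]phenyl}methylidene]-4-methylbenzenesulfonohydrazide
Conditions: TsNHNH2, THF/MeOH, rt
Reagents that add atoms: 4-methylbenzenesulfonohydrazide, Cc1ccc(cc1)S(=O)(=O)NN
Why: Condensation of the aldehyde with the sulfonyl hydrazide gives the E-hydrazone; the chromone carbonyl is a vinylogous ester and does not compete.

Step 11
Reactants: 5 {[4,6-bis(benzyloxy)-2-[4-(benzyloxy)phenyl]-1-benzofuran-3-yl]oxy}(trimethyl)silane; 15 N'-[(E)-{5-[5,7-bis(benzyloxy)-4-oxo-4H-chromen-2-yl]-2-[(triisopropylsilyl)oxy]phenyl}methylidene]-4-methylbenzenesulfonohydrazide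
Product: 20 (2R,3R)-5,7-bis(benzyloxy)-2-[4-(benzyloxy)phenyl]-3-{5-[5,7-bis(benzyloxy)-4-oxo-4H-chromen-2-yl]-2-[(triisopropylsilyl)oxy]phenyl}-2,3-dihydro-4H-chromen-4-one (2,3-cis), via hydrazone sodium salt 16 (not isolated), via aryldiazomethane 17 (not isolated), via silyloxycyclopropane 18 (not isolated), via cyclopropanol 19 (not isolated)
Conditions: 15, NaH, THF, 0 °C to rt, solvent exchanged for toluene; 5 (1.2 equiv), Rh2(S-PTAD)4 (1 mol%), BnEt3NCl (10 mol%), toluene, 40 °C; cannula filtration under argon; then MeOH (10 equiv), (nBu4N)2CeCl6 (5 mol%), 2,4,6-triisopropylbenzenethiol (30 mol%), MeCN, 400 nm LEDs, 10 °C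
Reagents that add atoms: none
Why: Proposed new method: salt 16 releases aryldiazomethane 17 slowly at 40 °C under phase transfer (Bamford–Stevens fragmentation), and Rh2(S-PTAD)4 turns it into an electrophilic aryl carbene that adds across the doubly oxygenated C2=C4 bond of 5 in a [2+1] cycloaddition, forming C2–C3 and C3–C4 in 18. The closest known reaction types are the dirhodium-catalysed asymmetric cyclopropanation of benzofurans and of silyl enol ethers, and the single-electron oxidative ring enlargement of bicyclic cyclopropanols through β-keto radicals (Dowd–Beckwith-type β-scission); neither has been shown on a fully substituted 2-aryl-3-silyloxybenzofuran, nor have the two been run in sequence. Methanol, assisted by the Lewis-acidic cerium chloride, then frees cyclopropanol 19 a little at a time; its alkoxide on tetravalent cerium gives an oxygen-centred radical at C4 by ligand-to-metal charge transfer at 400 nm, β-scission of the fusion bond C2–C4 forms the C4 ketone and a C2 radical, the thiol gives this radical a hydrogen atom, and the thiyl radical is returned to thiol by proton-coupled oxidation of trivalent cerium, which closes the catalytic cycle. Ring C is thus not closed by a cyclisation: it arises by one-carbon enlargement of the five-membered furan ring, through intermolecular cyclopropanation followed by endocyclic scission of the bond shared by the two small rings. C3 is set in the cyclopropanation by the chiral pocket of the four N-phthaloyl-(S)-adamantylglycinate ligands, which must fix both the face of 5 that is attacked and the endo position of ring D (over the benzofuran, away from ring B and the silyloxy group), because exo addition to the same face would give the opposite configuration at C3. C2 is set by substrate control: in the ring-enlarged radical the C3 aryl group stands pseudo-axial to avoid allylic 1,2-strain with the coplanar ring B, so the bulky thiol delivers hydrogen to the opposite face and ring B ends up cis to ring D, which is (2R,3R)-20. The step needs scission of C2–C4 and not of C3–C4; this is secured by the greater stabilisation of the C2 radical (lone pair of O1 plus the 4-benzyloxyphenyl ring, against a simple benzylic radical at C3) and by the strain released on enlargement, while neutral conditions and immediate consumption of 19 hold back its ionic opening along C3–C4.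

Step 12
Reactants: 20 (2R,3R)-5,7-bis(benzyloxy)-2-[4-(benzyloxy)phenyl]-3-{5-[5,7-bis(benzyloxy)-4-oxo-4H-chromen-2-yl]-2-[(triisopropylsilyl)oxy]phenyl}-2,3-dihydro-4H-chromen-4-one
Product: 21 (2R,3S)-5,7-bis(benzyloxy)-2-[4-(benzyloxy)phenyl]-3-{5-[5,7-bis(benzyloxy)-4-oxo-4H-chromen-2-yl]-2-[(triisopropylsilyl)oxy]phenyl}-2,3-dihydro-4H-chromen-4-one (2,3-trans)
Conditions: DBU (10 mol%), toluene, 0 °C to rt; AcOH quench
Reagents that add atoms: none
Why: Base-catalysed epimerisation through the C3 enolate (C3–H is α to the ketone and benzylic); thermodynamic control gives the 2,3-trans isomer with both aryl groups pseudo-equatorial, inverting C3 while C2 is untouched. A catalytic amidine in an aprotic solvent keeps the enolate concentration low and its reprotonation fast, so that β-elimination of the ring A aryloxide, which would racemise C2, should not compete.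

Step 13
Reactants: 21 (2R,3S)-5,7-bis(benzyloxy)-2-[4-(benzyloxy)phenyl]-3-{5-[5,7-bis(benzyloxy)-4-oxo-4H-chromen-2-yl]-2-[(triisopropylsilyl)oxy]phenyl}-2,3-dihydro-4H-chromen-4-one
Product: 22 (2R,3S)-5,7-bis(benzyloxy)-2-[4-(benzyloxy)phenyl]-3-{5-[5,7-bis(benzyloxy)-4-oxo-4H-chromen-2-yl]-2-hydroxyphenyl}-2,3-dihydro-4H-chromen-4-one
Conditions: HF·pyridine, THF/pyridine, 0 °C to rt
Reagents that add atoms: none
Why: Fluoride cleavage of the aryl silyl ether driven by the strong Si–F bond; the buffered, non-basic medium leaves C2, C3 and the benzyl ethers untouched.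

Step 14
Reactants: 22 (2R,3S)-5,7-bis(benzyloxy)-2-[4-(benzyloxy)phenyl]-3-{5-[5,7-bis(benzyloxy)-4-oxo-4H-chromen-2-yl]-2-hydroxyphenyl}-2,3-dihydro-4H-chromen-4-one
Product: 23 (2R,3S)-5,7-dihydroxy-3-[5-(5,7-dihydroxy-4-oxo-4H-chromen-2-yl)-2-hydroxyphenyl]-2-(4-hydroxyphenyl)-2,3-dihydro-4H-chromen-4-one
Conditions: H2 (1 atm), 10% Pd/C, EtOAc/MeOH, rt
Reagents that add atoms: none
Why: Hydrogenolysis of the five benzyl aryl ethers over palladium in a neutral medium; the reaction is stopped when hydrogen uptake ends so that the chromone C2=C3 bond and the benzylic C2–O1 bond of ring C are not reduced, and the absence of base keeps both stereocentres.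

## Compound list

1 | 4,6-dihydroxy-1-benzofuran-3(2H)-one | O=C1COc2cc(O)cc(O)c12 | starting material
2 | 4,6-bis(benzyloxy)-1-benzofuran-3(2H)-one | O=C1COc2cc(OCc3ccccc3)cc(OCc3ccccc3)c12 | intermediate
3 | 1-(benzyloxy)-4-bromobenzene | Brc1ccc(OCc2ccccc2)cc1 | starting material
4 | rac-4,6-bis(benzyloxy)-2-[4-(benzyloxy)phenyl]-1-benzofuran-3(2H)-one (racemate) | O=C1C(c2ccc(OCc3ccccc3)cc2)Oc2cc(OCc3ccccc3)cc(OCc3ccccc3)c12 | intermediate
5 | {[4,6-bis(benzyloxy)-2-[4-(benzyloxy)phenyl]-1-benzofuran-3-yl]oxy}(trimethyl)silane | C[Si](C)(C)Oc1c(-c2ccc(OCc3ccccc3)cc2)oc2cc(OCc3ccccc3)cc(OCc3ccccc3)c12 | intermediate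
6 | 1-(2,4,6-trihydroxyphenyl)ethan-1-one | CC(=O)c1c(O)cc(O)cc1O | starting material
7 | 1-[2,4-bis(benzyloxy)-6-hydroxyphenyl]ethan-1-one | CC(=O)c1c(O)cc(OCc2ccccc2)cc1OCc1ccccc1 | intermediate
8 | 3-bromo-4-hydroxybenzaldehyde | O=Cc1ccc(O)c(Br)c1 | starting material
9 | 3-bromo-4-(methoxymethoxy)benzaldehyde | COCOc1ccc(C=O)cc1Br | intermediate
10 | (E)-1-[2,4-bis(benzyloxy)-6-hydroxyphenyl]-3-[3-bromo-4-(methoxymethoxy)phenyl]prop-2-en-1-one | O=C(/C=C/c1ccc(OCOC)c(Br)c1)c1c(O)cc(OCc2ccccc2)cc1OCc1ccccc1 | intermediate
11 | 5,7-bis(benzyloxy)-2-[3-bromo-4-(methoxymethoxy)phenyl]-4H-chromen-4-one (not isolated) | COCOc1ccc(-c2cc(=O)c3c(OCc4ccccc4)cc(OCc4ccccc4)cc3o2)cc1Br | intermediate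
12 | 5,7-bis(benzyloxy)-2-(3-bromo-4-hydroxyphenyl)-4H-chromen-4-one | Oc1ccc(-c2cc(=O)c3c(OCc4ccccc4)cc(OCc4ccccc4)cc3o2)cc1Br | intermediate
13 | 5,7-bis(benzyloxy)-2-{3-bromo-4-[(triisopropylsilyl)oxy]phenyl}-4H-chromen-4-one | CC(C)[Si](Oc1ccc(-c2cc(=O)c3c(OCc4ccccc4)cc(OCc4ccccc4)cc3o2)cc1Br)(C(C)C)C(C)C | intermediate
14 | 5-[5,7-bis(benzyloxy)-4-oxo-4H-chromen-2-yl]-2-[(triisopropylsilyl)oxy]benzaldehyde | CC(C)[Si](Oc1ccc(-c2cc(=O)c3c(OCc4ccccc4)cc(OCc4ccccc4)cc3o2)cc1C=O)(C(C)C)C(C)C | intermediate
15 | N'-[(E)-{5-[5,7-bis(benzyloxy)-4-oxo-4H-chromen-2-yl]-2-[(triisopropylsilyl)oxy]phenyl}methylidene]-4-methylbenzenesulfonohydrazide | Cc1ccc(cc1)S(=O)(=O)N/N=C/c1cc(-c2cc(=O)c3c(OCc4ccccc4)cc(OCc4ccccc4)cc3o2)ccc1O[Si](C(C)C)(C(C)C)C(C)C | intermediate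
16 | sodium salt of tosylhydrazone 15 (not isolated) | [Na+].Cc1ccc(cc1)S(=O)(=O)[N-]/N=C/c1cc(-c2cc(=O)c3c(OCc4ccccc4)cc(OCc4ccccc4)cc3o2)ccc1O[Si](C(C)C)(C(C)C)C(C)C | intermediate
17 | 5,7-bis(benzyloxy)-2-{3-(diazomethyl)-4-[(triisopropylsilyl)oxy]phenyl}-4H-chromen-4-one (not isolated) | [N-]=[N+]=Cc1cc(-c2cc(=O)c3c(OCc4ccccc4)cc(OCc4ccccc4)cc3o2)ccc1O[Si](C(C)C)(C(C)C)C(C)C | intermediate
18 | (1R,1aR,6bR)-4,6-bis(benzyloxy)-1a-[4-(benzyloxy)phenyl]-1-{5-[5,7-bis(benzyloxy)-4-oxo-4H-chromen-2-yl]-2-[(triisopropylsilyl)oxy]phenyl}-6b-[(trimethylsilyl)oxy]-1a,6b-dihydro-1H-cyclopropa[b][1]benzofuran; ring D endo, on the side of the ring oxygen and the benzo ring (not isolated) | C[Si](C)(C)O[C@]12c3c(OCc4ccccc4)cc(OCc4ccccc4)cc3O[C@@]1(c1ccc(OCc3ccccc3)cc1)[C@H]2c1cc(-c2cc(=O)c3c(OCc4ccccc4)cc(OCc4ccccc4)cc3o2)ccc1O[Si](C(C)C)(C(C)C)C(C)C | intermediate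
19 | (1S,1aR,6bR)-4,6-bis(benzyloxy)-1a-[4-(benzyloxy)phenyl]-1-{5-[5,7-bis(benzyloxy)-4-oxo-4H-chromen-2-yl]-2-[(triisopropylsilyl)oxy]phenyl}-1,1a-dihydro-6bH-cyclopropa[b][1]benzofuran-6b-ol; same spatial arrangement as 18 (not isolated) | O[C@]12c3c(OCc4ccccc4)cc(OCc4ccccc4)cc3O[C@@]1(c1ccc(OCc3ccccc3)cc1)[C@H]2c1cc(-c2cc(=O)c3c(OCc4ccccc4)cc(OCc4ccccc4)cc3o2)ccc1O[Si](C(C)C)(C(C)C)C(C)C | intermediate
20 | (2R,3R)-5,7-bis(benzyloxy)-2-[4-(benzyloxy)phenyl]-3-{5-[5,7-bis(benzyloxy)-4-oxo-4H-chromen-2-yl]-2-[(triisopropylsilyl)oxy]phenyl}-2,3-dihydro-4H-chromen-4-one (2,3-cis) | O=C1c2c(OCc3ccccc3)cc(OCc3ccccc3)cc2O[C@@H](c2ccc(OCc3ccccc3)cc2)[C@H]1c1cc(-c2cc(=O)c3c(OCc4ccccc4)cc(OCc4ccccc4)cc3o2)ccc1O[Si](C(C)C)(C(C)C)C(C)C | intermediate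
21 | (2R,3S)-5,7-bis(benzyloxy)-2-[4-(benzyloxy)phenyl]-3-{5-[5,7-bis(benzyloxy)-4-oxo-4H-chromen-2-yl]-2-[(triisopropylsilyl)oxy]phenyl}-2,3-dihydro-4H-chromen-4-one (2,3-trans) | O=C1c2c(OCc3ccccc3)cc(OCc3ccccc3)cc2O[C@@H](c2ccc(OCc3ccccc3)cc2)[C@@H]1c1cc(-c2cc(=O)c3c(OCc4ccccc4)cc(OCc4ccccc4)cc3o2)ccc1O[Si](C(C)C)(C(C)C)C(C)C | intermediate
22 | (2R,3S)-5,7-bis(benzyloxy)-2-[4-(benzyloxy)phenyl]-3-{5-[5,7-bis(benzyloxy)-4-oxo-4H-chromen-2-yl]-2-hydroxyphenyl}-2,3-dihydro-4H-chromen-4-one | O=C1c2c(OCc3ccccc3)cc(OCc3ccccc3)cc2O[C@@H](c2ccc(OCc3ccccc3)cc2)[C@@H]1c1cc(-c2cc(=O)c3c(OCc4ccccc4)cc(OCc4ccccc4)cc3o2)ccc1O | intermediate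
23 | (2R,3S)-5,7-dihydroxy-3-[5-(5,7-dihydroxy-4-oxo-4H-chromen-2-yl)-2-hydroxyphenyl]-2-(4-hydroxyphenyl)-2,3-dihydro-4H-chromen-4-one | O=C1c2c(O)cc(O)cc2O[C@@H](c2ccc(O)cc2)[C@@H]1c1cc(-c2cc(=O)c3c(O)cc(O)cc3o2)ccc1O | target

## Step count and risk

Total step count: 14 (steps 1–3 for the benzofuran, steps 4–10 for the ring D fragment, steps 11–14 in common).

Longest linear sequence: 10 steps (8 → 9 → 10 → 12 → 13 → 14 → 15 → 20 → 21 → 22 → 23; steps 5 to 14).

**Step 11 (key step, proposed new method).** Several processes can divert it: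
- The carbene may fail to engage the fully substituted C2=C4 bond and be lost to dimerisation, azine formation or insertion into C–H bonds.
- Facial or endo/exo control in the cyclopropanation may be incomplete, and either leak lowers the enantiomeric purity at C3.
- The donor-substituted cyclopropanol may open ionically along C3–C4, which returns a five-membered ketone.
- Tetravalent cerium may over-oxidise the C2 radical to an oxocarbenium ion, followed by loss of the C3 proton.
- Hydrogen transfer to C2 may show poor facial selectivity. Any 2,3-trans isomer formed directly belongs to the enantiomeric series and has to be removed by chromatography before step 12, so this leak costs material but not enantiopurity as long as 20 does not epimerise during purification.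

Fallback, by known chemistry, setting out from 7 and 13 and returning to the route at 21:
- Ketone 7 is converted into its methoxymethyl ether F1 (MOMCl, iPr2NEt).
- Palladium-catalysed α-arylation of this methyl ketone with bromide 13 (Pd2(dba)3, Xantphos, K3PO4, toluene, 90 °C) gives the protected deoxybenzoin F2.
- Methanolic HCl removes the acetal to give the 2-hydroxydeoxybenzoin F3.
- Condensation with 4-(benzyloxy)benzaldehyde (piperidine, EtOH, reflux; Knoevenagel-type condensation and oxa-Michael closure) gives the thermodynamic 2,3-trans flavanone as the racemate F4.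
- Preparative chromatography on a chiral stationary phase separates F4 into 21 and its (2S,3R) enantiomer F5.

This fallback gives up the catalytic control of configuration but uses only established reactions.

**Step 2.** Over-arylation at C2, O-arylation, or aerobic oxidation of the electron-rich product enolate may erode the mono-arylated ketone. Fallback, setting out from 2 and returning at 4: metal-free electrophilic arylation. The symmetrical diaryliodonium salt bis[4-(benzyloxy)phenyl]iodonium 4-methylbenzenesulfonate F6 is prepared from 1-(benzyloxy)-4-iodobenzene, mCPBA, TsOH·H2O and benzyl phenyl ether. The lithium enolate of 2 (LiN(SiMe3)2, THF, −78 °C) is arylated with F6; after one aryl transfer the iodoarene is released and no catalyst remains to promote a second arylation.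

**Step 9.** Oxidative addition into the bromide ortho to the bulky silyloxy group may be slow, and hydrodebromination may take over. Fallback, setting out from 13 and returning at 14: Stille coupling with tributyl(vinyl)stannane (Pd(PPh3)4, toluene, 100 °C) gives the vinylarene F7. Lemieux–Johnson cleavage (OsO4 cat., NaIO4, 2,6-lutidine, dioxane/water) then gives 14; the electron-poor chromone alkene is not attacked.

**Step 12.** Retro-oxa-Michael opening of ring C from the C3 enolate and re-closure would erode the configuration at C2, and the equilibration may stop short of completion. Fallback, setting out from 20 and returning at 23: the base is avoided altogether and the order is changed. Compound 20 is desilylated (HF·pyridine) to the cis phenol F8 and hydrogenolysed (H2, Pd/C) to the cis hexaphenol F9. F9 is then equilibrated to 23 in dilute methanolic HCl at 40 °C by acid-catalysed enolisation, under which no phenoxide can be expelled.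

**Step 14.** Over-reduction of the chromone C2=C3 bond, or hydrogenolysis of the benzylic C2–O1 bond of ring C to a dihydrochalcone, may accompany debenzylation. Fallback, setting out from 22 and returning at 23: non-reductive Lewis-acid debenzylation with BCl3 and pentamethylbenzene as cation scavenger (CH2Cl2, −78 °C). It makes no new intermediate.

## Further compounds

F1 | step 11 | 1-[2,4-bis(benzyloxy)-6-(methoxymethoxy)phenyl]ethan-1-one | CC(=O)c1c(OCOC)cc(OCc2ccccc2)cc1OCc1ccccc1
F2 | step 11 | 1-[2,4-bis(benzyloxy)-6-(methoxymethoxy)phenyl]-2-{5-[5,7-bis(benzyloxy)-4-oxo-4H-chromen-2-yl]-2-[(triisopropylsilyl)oxy]phenyl}ethan-1-one | COCOc1cc(OCc2ccccc2)cc(OCc2ccccc2)c1C(=O)Cc1cc(-c2cc(=O)c3c(OCc4ccccc4)cc(OCc4ccccc4)cc3o2)ccc1O[Si](C(C)C)(C(C)C)C(C)C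
F3 | step 11 | 1-[2,4-bis(benzyloxy)-6-hydroxyphenyl]-2-{5-[5,7-bis(benzyloxy)-4-oxo-4H-chromen-2-yl]-2-[(triisopropylsilyl)oxy]phenyl}ethan-1-one | Oc1cc(OCc2ccccc2)cc(OCc2ccccc2)c1C(=O)Cc1cc(-c2cc(=O)c3c(OCc4ccccc4)cc(OCc4ccccc4)cc3o2)ccc1O[Si](C(C)C)(C(C)C)C(C)C
F4 | step 11 | rac-(2R*,3S*)-5,7-bis(benzyloxy)-2-[4-(benzyloxy)phenyl]-3-{5-[5,7-bis(benzyloxy)-4-oxo-4H-chromen-2-yl]-2-[(triisopropylsilyl)oxy]phenyl}-2,3-dihydro-4H-chromen-4-one (racemate, relative configuration shown) | O=C1c2c(OCc3ccccc3)cc(OCc3ccccc3)cc2O[C@@H](c2ccc(OCc3ccccc3)cc2)[C@@H]1c1cc(-c2cc(=O)c3c(OCc4ccccc4)cc(OCc4ccccc4)cc3o2)ccc1O[Si](C(C)C)(C(C)C)C(C)C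
F5 | step 11 | (2S,3R)-5,7-bis(benzyloxy)-2-[4-(benzyloxy)phenyl]-3-{5-[5,7-bis(benzyloxy)-4-oxo-4H-chromen-2-yl]-2-[(triisopropylsilyl)oxy]phenyl}-2,3-dihydro-4H-chromen-4-one (enantiomer of 21) | O=C1c2c(OCc3ccccc3)cc(OCc3ccccc3)cc2O[C@H](c2ccc(OCc3ccccc3)cc2)[C@H]1c1cc(-c2cc(=O)c3c(OCc4ccccc4)cc(OCc4ccccc4)cc3o2)ccc1O[Si](C(C)C)(C(C)C)C(C)C
F6 | step 2 | bis[4-(benzyloxy)phenyl]iodonium 4-methylbenzenesulfonate | Cc1ccc(cc1)S(=O)(=O)[O-].c1ccc(COc2ccc([I+]c3ccc(OCc4ccccc4)cc3)cc2)cc1
F7 | step 9 | 5,7-bis(benzyloxy)-2-{3-ethenyl-4-[(triisopropylsilyl)oxy]phenyl}-4H-chromen-4-one | C=Cc1cc(-c2cc(=O)c3c(OCc4ccccc4)cc(OCc4ccccc4)cc3o2)ccc1O[Si](C(C)C)(C(C)C)C(C)C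
F8 | step 12 | (2R,3R)-5,7-bis(benzyloxy)-2-[4-(benzyloxy)phenyl]-3-{5-[5,7-bis(benzyloxy)-4-oxo-4H-chromen-2-yl]-2-hydroxyphenyl}-2,3-dihydro-4H-chromen-4-one (2,3-cis) | O=C1c2c(OCc3ccccc3)cc(OCc3ccccc3)cc2O[C@@H](c2ccc(OCc3ccccc3)cc2)[C@H]1c1cc(-c2cc(=O)c3c(OCc4ccccc4)cc(OCc4ccccc4)cc3o2)ccc1O
F9 | step 12 | (2R,3R)-5,7-dihydroxy-3-[5-(5,7-dihydroxy-4-oxo-4H-chromen-2-yl)-2-hydroxyphenyl]-2-(4-hydroxyphenyl)-2,3-dihydro-4H-chromen-4-one (2,3-cis) | O=C1c2c(O)cc(O)cc2O[C@@H](c2ccc(O)cc2)[C@H]1c1cc(-c2cc(=O)c3c(O)cc(O)cc3o2)ccc1O
F0 | step 14 | none | none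
A1 | alternative 1 | cis-4-[4-(benzyloxy)phenyl]-3-{2-(benzyloxy)-5-[5,7-bis(benzyloxy)-4-oxo-4H-chromen-2-yl]phenyl}oxetan-2-one | O=C1O[C@@H](c2ccc(OCc3ccccc3)cc2)[C@H]1c1cc(-c2cc(=O)c3c(OCc4ccccc4)cc(OCc4ccccc4)cc3o2)ccc1OCc1ccccc1
A2 | alternative 1 | {2-(benzyloxy)-5-[5,7-bis(benzyloxy)-4-oxo-4H-chromen-2-yl]phenyl}ketene | O=C=Cc1cc(-c2cc(=O)c3c(OCc4ccccc4)cc(OCc4ccccc4)cc3o2)ccc1OCc1ccccc1
A3 | alternative 1 | 4-(benzyloxy)benzaldehyde | O=Cc1ccc(OCc2ccccc2)cc1
A4 | alternative 2 | 2,3-trans flavanone with five methoxymethyl ethers and free ring D phenol | O=C1c2c(OCOC)cc(OCOC)cc2O[C@@H](c2ccc(OCOC)cc2)[C@@H]1c1cc(-c2cc(=O)c3c(OCOC)cc(OCOC)cc3o2)ccc1O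
A5 | alternative 2 | 2-formyl-3,5-bis(methoxymethoxy)phenyl ether of the C2 benzylic alcohol, with C3 acetate and ring D tert-butyldimethylsilyl ether (C2 as in the target, C3 unspecified) | O=Cc1c(OCOC)cc(OCOC)cc1O[C@@H](c1ccc(OCOC)cc1)C(OC(C)=O)c1cc(-c2cc(=O)c3c(OCOC)cc(OCOC)cc3o2)ccc1O[Si](C)(C)C(C)(C)C
A6 | alternative 3 | protected 2,3-trans-4-methoxyflavan with ring D benzyl carbonate | CO[C@H]1c2c(OCc3ccccc3)cc(OCc3ccccc3)cc2O[C@@H](c2ccc(OCc3ccccc3)cc2)[C@@H]1c1cc(-c2cc(=O)c3c(OCc4ccccc4)cc(OCc4ccccc4)cc3o2)ccc1OC(=O)OCc1ccccc1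
A7 | alternative 3 | benzyl 2-{(E)-2-[4-(benzyloxy)phenyl]ethenyl}-4-[5,7-bis(benzyloxy)-4-oxo-4H-chromen-2-yl]phenyl carbonate | O=C(OCc1ccccc1)Oc1ccc(-c2cc(=O)c3c(OCc4ccccc4)cc(OCc4ccccc4)cc3o2)cc1/C=C/c1ccc(OCc2ccccc2)cc1
A8 | alternative 3 | 2,4-bis(benzyloxy)-6-hydroxybenzaldehyde | O=Cc1c(O)cc(OCc2ccccc2)cc1OCc1ccccc1
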